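## Plan

1. The spiro[4.5]decane is numbered C1 (CHOH), C2 (side-chain CH), C5 (spiro), C6 (C(CH3)OH), C9 (enal-bearing carbon) and C10 (hydroxypropyl CH). The C1 hydroxyl, quaternary C5 and oxygenated C6 form a β-hydroxy-carbonyl array, and C10 lies trans to the C1 oxygen on the five-membered ring. This is the imprint of an anti 1,2-shift of C10 from C6 onto C5 of a C1–C5 epoxide.
2. The retrosynthesis cuts, in order: the side-chain C=C next to CH2OH (aldol condensation with a C11 dienal), C6–CH3, C5–C10 (semipinacol shift), C5–C6 (alkenyllithium plus ketone), C2–CH2 (Pd allylation of malonate), and the C9/C10 substituents (conjugate addition–allylation).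
3. In the forward direction two five-membered rings, from cyclopentenone and cyclopentane-1,3-dione, are joined at C5–C6 and the C1=C5 alkene is epoxidised. Enlargement of the cyclopentanol then creates the six-membered ring and the spiro centre. Methyl, hydroxypropyl and enal follow, and the triene chain comes last.
4. Stereochemistry: C9 (a relay centre, later sp2) comes from catalytic asymmetric conjugate addition, and C10 is set trans to it. C2 comes from CBS reduction and net-retentive Pd allylation. The C1/C5 epoxide comes from hydroxyl-directed delivery anti to the C2 arm, C5 from inversion in the shift, and C6 from axial methyl attack anti to C1. The Z enal and the E side-chain enal are set under thermodynamic control, and the central E alkene by Heck coupling.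

Key step: step 11

Assumption: the hand of the ferrocenyl diphosphine in step 1 is taken as the one that delivers isopropenyl to the enone face giving the (3S) adduct. The sense of induction has to be checked by correlation, and the antipodal ligand is used if it is opposite.

## Route

Step 1
Reactants: 1 cyclopent-2-en-1-one
Product: 3 (2R,3S)-2-allyl-3-(prop-1-en-2-yl)cyclopentan-1-one, via bromomagnesium (3S)-3-(prop-1-en-2-yl)cyclopent-1-en-1-olate 2 (not isolated)
Conditions: CH2=C(Me)MgBr, CuBr·SMe2 (5 mol %), Josiphos-type ferrocenyl diphosphine (6 mol %), t-BuOMe, −75 °C; then allyl iodide, DMPU, −75 → −20 °C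
Reagents that add atoms: isopropenylmagnesium bromide, CC(=C)[Mg]Br; allyl iodide, C=CCI
Why: Cu-catalysed asymmetric conjugate addition of a Grignard reagent to a cyclic enone should set C3 (later C9) under ligand control, and the regiodefined magnesium enolate is allylated anti to the new substituent, which gives the trans product and fixes C2 (later C10).

Step 2
Reactants: 4 cyclopentane-1,3-dione
Product: 5 3-bromocyclopent-2-en-1-one
Conditions: (COBr)2, DMF (cat.), CH2Cl2, 0 °C → rt
Reagents that add atoms: oxalyl bromide, O=C(Br)C(=O)Br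
Why: Vilsmeier-type activation of the enol of a cyclic 1,3-dione followed by addition–elimination of bromide is the standard entry to β-bromo enones.

Step 3
Reactants: 5 3-bromocyclopent-2-en-1-one
Product: 6 (1R)-3-bromocyclopent-2-en-1-ol
Conditions: (S)-Me-CBS (15 mol %), BH3·SMe2, THF, −30 °C; MeOH quench
Reagents that add atoms: none
Why: In this Corey–Bakshi–Shibata reduction the bromoalkenyl arm acts as the large group and the ring CH2 as the small one, so the (S)-oxazaborolidine should deliver hydride to give the (R) carbinol, the later C2 centre.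

Step 4
Reactants: 6 (1R)-3-bromocyclopent-2-en-1-ol
Product: 7 (1R)-3-bromocyclopent-2-en-1-yl methyl carbonate
Conditions: ClCO2Me, pyridine, CH2Cl2, 0 °C
Reagents that add atoms: methyl chloroformate, COC(=O)Cl
Why: O-acylation under basic, non-ionising conditions activates the allylic alcohol without touching the stereocentre.

Step 5
Reactants: 7 (1R)-3-bromocyclopent-2-en-1-yl methyl carbonate; 8 dimethyl malonate
Product: 9 dimethyl 2-[(1S)-3-bromocyclopent-2-en-1-yl]propanedioate
Conditions: Pd2(dba)3·CHCl3 (2.5 mol %), PPh3 (10 mol %), THF, rt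
Reagents that add atoms: none
Why: In this Tsuji–Trost alkylation under neutral carbonate conditions, ionisation and attack of the soft nucleophile both occur anti to Pd (net retention), attack goes to the CH terminus remote from bromine, and the allylic C–O bond adds to Pd(0) at room temperature well before the alkenyl C–Br bond.

Step 6
Reactants: 9 dimethyl 2-[(1S)-3-bromocyclopent-2-en-1-yl]propanedioate
Product: 10 methyl 2-[(1S)-3-bromocyclopent-2-en-1-yl]acetate
Conditions: LiCl, H2O, DMSO, 150 °C
Reagents that add atoms: none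
Why: Krapcho dealkoxycarbonylation removes one ester under neutral conditions, and the allylic stereocentre is not acidic and is not affected.

Step 7
Reactants: 10 methyl 2-[(1S)-3-bromocyclopent-2-en-1-yl]acetate
Product: 11 2-[(1S)-3-bromocyclopent-2-en-1-yl]ethan-1-ol
Conditions: DIBAL-H (2.5 equiv), CH2Cl2, −78 → 0 °C; Rochelle salt
Reagents that add atoms: none
Why: DIBAL-H reduces the ester to the primary alcohol and leaves the alkenyl bromide intact.

Step 8
Reactants: 11 2-[(1S)-3-bromocyclopent-2-en-1-yl]ethan-1-ol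
Product: 12 {2-[(1S)-3-bromocyclopent-2-en-1-yl]ethoxy}(tert-butyl)dimethylsilane
Conditions: TBSCl, imidazole, CH2Cl2, rt
Reagents that add atoms: tert-butyldimethylsilyl chloride, CC(C)(C)[Si](C)(C)Cl
Why: Standard silylation gives an arm that tolerates organolithium, peroxide and mild Lewis acid and can later be released by acid methanolysis.

Step 9
Reactants: 12 {2-[(1S)-3-bromocyclopent-2-en-1-yl]ethoxy}(tert-butyl)dimethylsilane; 3 (2R,3S)-2-allyl-3-(prop-1-en-2-yl)cyclopentan-1-one
Product: 14 (1S,2R,3S)-2-allyl-1-[(3S)-3-{2-[(tert-butyldimethylsilyl)oxy]ethyl}cyclopent-1-en-1-yl]-3-(prop-1-en-2-yl)cyclopentan-1-ol, via [(3S)-3-{2-[(tert-butyldimethylsilyl)oxy]ethyl}cyclopent-1-en-1-yl]lithium 13 (not isolated)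
Conditions: t-BuLi (2.0 equiv), Et2O, −78 °C; then 3 premixed with LaCl3·2LiCl, THF, −78 °C; aq. NH4Cl
Reagents that add atoms: tert-butyllithium, [Li]C(C)(C)C (lithium only in 13)
Why: Bromine–lithium exchange and lanthanide-assisted 1,2-addition (which suppresses enolisation) form C5–C6, and the nucleophile enters anti to the adjacent allyl group, as is usual for trans-2,3-disubstituted cyclopentanones, which sets the (S) carbinol.

Step 10
Reactants: 14 the bicyclopentyl allylic alcohol
Product: 15 (1S,2R,3S)-2-allyl-1-[(1R,4S,5S)-4-{2-[(tert-butyldimethylsilyl)oxy]ethyl}-6-oxabicyclo[3.1.0]hexan-1-yl]-3-(prop-1-en-2-yl)cyclopentan-1-ol (C1–C5 epoxide anti to the C2 arm)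
Conditions: VO(acac)2 (5 mol %), t-BuOOH (decane), CH2Cl2, 0 °C
Reagents that add atoms: tert-butyl hydroperoxide, CC(C)(C)OO
Why: Vanadium-catalysed hydroxyl-directed epoxidation (Sharpless–Michaelson) selects the allylic trisubstituted alkene over allyl and isopropenyl, and oxygen is delivered to the face anti to the C2 arm, the face whose reactive rotamer also keeps the branched C10 away from C4.

Step 11
Reactants: 15 the bicyclopentyl epoxy alcohol
Product: 16 (1S,2S,5S,9S,10R)-10-allyl-2-{2-[(tert-butyldimethylsilyl)oxy]ethyl}-1-hydroxy-9-(prop-1-en-2-yl)spiro[4.5]decan-6-one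
Conditions: ZnBr2 (0.5 equiv), CH2Cl2, 0 °C → rt
Reagents that add atoms: none
Why: ZnBr2 binds the epoxide oxygen and the C6 hydroxyl, the tertiary C5–O bond lengthens, and the C6–C10 bond lying antiperiplanar to it shifts from C6 to C5 while the carbinol collapses to the C6 ketone in a concerted 1,2-shift. The closest known reaction is the Lewis-acid semipinacol rearrangement of tertiary 2,3-epoxy alcohols to β-hydroxy ketones with a quaternary α-carbon, including 1-(epoxycycloalkyl)cycloalkanol to spiro ketone cases. The six-membered ring is not closed by a cyclisation but arises by one-carbon enlargement of the cyclopentanol (C5 is inserted between C6 and C10), which turns the bicyclopentyl into the spiro[4.5]decane. The one new stereocentre, quaternary C5, is fixed by inversion at the epoxide carbon, so C10 ends trans to the C1 oxygen, while C1 keeps the epoxide configuration and C10 migrates with retention. The step needs C10 rather than C7 to migrate and a shift that outruns proton loss or capture of the developing C5 cation by the isopropenyl group; C10 is the more substituted and better migrating carbon, and with the (S) carbinol the chelated hydroxyl sits in the narrow sector between C1 and the epoxide oxygen, which places C10 and not C7 anti to the C5–O bond. The mild chelating Lewis acid should keep the process concerted and leave the silyl ether and both alkenes untouched.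

Step 12
Reactants: 16 the spiro β-hydroxy ketone
Product: 17 (1S,2S,5S,9S,10R)-10-allyl-1-[(tert-butyldimethylsilyl)oxy]-2-{2-[(tert-butyldimethylsilyl)oxy]ethyl}-9-(prop-1-en-2-yl)spiro[4.5]decan-6-one
Conditions: TBSOTf, 2,6-lutidine, CH2Cl2, −78 → 0 °C
Reagents that add atoms: tert-butyldimethylsilyl triflate, CC(C)(C)[Si](C)(C)OS(=O)(=O)C(F)(F)F
Why: Silyl triflate silylation of the hindered C1 alcohol blocks retro-aldol cleavage and chelation in the next step and adds bulk to the C1 face of the ketone.

Step 13
Reactants: 17 the bis-silyl spiro ketone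
Product: 18 (1S,2S,5S,6S,9S,10R)-10-allyl-1-[(tert-butyldimethylsilyl)oxy]-2-{2-[(tert-butyldimethylsilyl)oxy]ethyl}-6-methyl-9-(prop-1-en-2-yl)spiro[4.5]decan-6-ol
Conditions: MeLi (3 equiv), Et2O, −78 → −20 °C; aq. NH4Cl
Reagents that add atoms: methyllithium, [Li]C
Why: This is a 1,2-addition of methyllithium; in the chair with allyl and isopropenyl equatorial the siloxy-bearing C1 is axial and blocks the equatorial trajectory, so methyl should enter axially from the C4 side and give the (6S) carbinol with OH cis to C1.

Step 14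
Reactants: 18 the C6 tertiary alcohol
Product: 20 3-[(1S,2S,5S,6S,9S,10R)-1-[(tert-butyldimethylsilyl)oxy]-2-{2-[(tert-butyldimethylsilyl)oxy]ethyl}-6-hydroxy-6-methyl-9-(prop-1-en-2-yl)spiro[4.5]decan-10-yl]propan-1-ol, via the corresponding 3-(disiamylboryl)propyl compound 19 (not isolated)
Conditions: Sia2BH, THF, 0 °C; then NaOH, H2O2, 0 °C
Reagents that add atoms: disiamylborane, CC(C)C(C)BC(C)C(C)C (boron only in 19); hydrogen peroxide, OO
Why: In Brown hydroboration–oxidation the bulky dialkylborane reacts with the monosubstituted allyl alkene much faster than with the hindered 1,1-disubstituted isopropenyl group and places boron on the terminal carbon.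

Step 15
Reactants: 20 the primary alcohol
Product: 21 the tert-butyldiphenylsilyl ether of 20 at the hydroxypropyl oxygen (all stereocentres unchanged)
Conditions: TBDPSCl, imidazole, CH2Cl2, rt
Reagents that add atoms: tert-butyldiphenylsilyl chloride, CC(C)(C)[Si](Cl)(c1ccccc1)c1ccccc1
Why: Selective silylation of the primary alcohol (the tertiary C6 OH stays free) installs a group that survives the acid methanolysis used later to free the C2 arm.

Step 16
Reactants: 21 the TBDPS ether
Product: 23 2-[(1S,2S,5S,6S,9S,10R)-1-[(tert-butyldimethylsilyl)oxy]-2-{2-[(tert-butyldimethylsilyl)oxy]ethyl}-10-{3-[(tert-butyldiphenylsilyl)oxy]propyl}-6-hydroxy-6-methylspiro[4.5]decan-9-yl]prop-2-enal, via the 3-hydroxyprop-1-en-2-yl allylic alcohol 22 (not isolated)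
Conditions: SeO2 (0.3 equiv), t-BuOOH, CH2Cl2, rt; crude, then Dess–Martin periodinane, NaHCO3, CH2Cl2, rt
Reagents that add atoms: tert-butyl hydroperoxide, CC(C)(C)OO
Why: Sharpless-modified Riley allylic oxidation (ene reaction then [2,3]-shift) of a ring-bound isopropenyl group attacks its methyl group, the only unhindered allylic position of the only alkene left, and Dess–Martin oxidation brings the alcohol/aldehyde mixture to the aldehyde.

Step 17
Reactants: 23 the 2-substituted acrolein
Product: 24 (2Z)-2-[(1S,2S,5S,6S,10R)-1-[(tert-butyldimethylsilyl)oxy]-2-{2-[(tert-butyldimethylsilyl)oxy]ethyl}-10-{3-[(tert-butyldiphenylsilyl)oxy]propyl}-6-hydroxy-6-methylspiro[4.5]decan-9-ylidene]propanal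
Conditions: RuHCl(CO)(PPh3)3 (5 mol %), toluene, 80 °C
Reagents that add atoms: none
Why: Metal-hydride addition–β-hydride elimination, known for 2-alkylacroleins going to 2-methylalk-2-enals and for α-methylene carbonyl compounds, moves the C=C into the more substituted conjugated position, and its reversibility should favour the Z isomer, in which the flat CHO rather than CH3 faces the substituted C10.

Step 18
Reactants: 24 the Z enal
Product: 25 the dimethyl acetal of 24 with the C2 arm freed to 2-hydroxyethyl (C1 OTBS, TBDPS ether, C6 OH and Z alkene unchanged)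
Conditions: HC(OMe)3, CSA (0.2 equiv), MeOH, 0 °C → rt
Reagents that add atoms: trimethyl orthoformate, COC(OC)OC
Why: Acid-catalysed acetalisation and methanolysis of the primary TBS ether run under the same conditions, while the hindered secondary TBS ether and the TBDPS ether are much slower to cleave; the acetal masks the enal and its γ-hydrogen at C10 against the base and hydride to come.

Step 19
Reactants: 25 the hydroxy acetal
Product: 26 the corresponding C2 acetaldehyde (arm CH2CHO)
Conditions: Dess–Martin periodinane, NaHCO3, CH2Cl2, 0 °C → rt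
Reagents that add atoms: none
Why: Buffered Dess–Martin oxidation converts the only primary alcohol into the aldehyde and spares the acetal, the silyl ethers and the tertiary alcohol.

Step 20
Reactants: 27 6-methylhept-5-en-2-one
Product: 29 6-methylhepta-1,5-dien-2-yl trifluoromethanesulfonate, via lithium 6-methylhepta-1,5-dien-2-olate 28 (not isolated)
Conditions: LDA, THF, −78 °C; then PhNTf2, −78 → 0 °C
Reagents that add atoms: lithium diisopropylamide, CC(C)N([Li])C(C)C (lithium only in 28); N-phenylbis(trifluoromethanesulfonimide), O=S(=O)(N(c1ccccc1)S(=O)(=O)C(F)(F)F)C(F)(F)F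
Why: Kinetic deprotonation of the methyl ketone at CH3 and O-triflation of the enolate give the terminal enol triflate.

Step 21
Reactants: 29 6-methylhepta-1,5-dien-2-yl trifluoromethanesulfonate; 30 acrolein
Product: 31 (2E)-8-methyl-4-methylidenenona-2,7-dienal
Conditions: Pd(OAc)2 (5 mol %), PPh3 (10 mol %), Et3N, BHT, DMF, 60 °C
Reagents that add atoms: none
Why: Heck vinylation of an enol triflate with an acceptor alkene gives the conjugated dienal, and syn insertion followed by syn β-hydride elimination sets the E alkene.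

Step 22
Reactants: 26 the C2 acetaldehyde; 31 (2E)-8-methyl-4-methylidenenona-2,7-dienal
Product: 33 the (2E,4E)-2-(spirodecan-2-yl)-10-methyl-6-methylideneundeca-2,4,9-trienal (side-chain CHO trans to the dienyl residue), via the β-hydroxy aldehyde aldol adduct 32 (not isolated)
Conditions: 31 (3 equiv), NaOH (0.3 equiv), MeOH, 0 °C → rt, slow addition of 26
Reagents that add atoms: none
Why: This is a crossed aldol condensation of Claisen–Schmidt type, as in cinnamaldehyde plus propanal; 31 has no acidic α- or γ-hydrogen and is used in excess, so 26 is the only donor, and reversible addition with E1cB dehydration should give the more stable E 2-alkyl enal.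

Step 23
Reactants: 33 the trienal
Product: 34 the corresponding (2E,4E)-trienol (side-chain CH2OH)
Conditions: NaBH4, CeCl3·7H2O, MeOH, −40 °C
Reagents that add atoms: none
Why: Luche reduction gives clean 1,2-reduction of the conjugated aldehyde, and the dimethyl acetal is unaffected in methanol.

Step 24
Reactants: 34 the protected trienol
Product: 35 the tetraol dimethyl acetal (C1 OH, C6 OH, hydroxypropyl OH and side-chain CH2OH free)
Conditions: TBAF (5 equiv), THF, rt → 40 °C
Reagents that add atoms: none
Why: Fluoride desilylation removes the TBDPS and the hindered C1 TBS ethers while the base-sensitive enal is still masked.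

Step 25
Reactants: 35 the tetraol dimethyl acetal
Product: 36 CNP0246965.1, (1S,2S,5S,6S,10R; 9Z; side chain E,E)
Conditions: PPTS (0.1 equiv), acetone/H2O 10:1, 0 °C → rt
Reagents that add atoms: water, O
Why: α,β-Unsaturated acetals hydrolyse through a stabilised oxocarbenium ion much faster than the trienyl carbinol ionises, and that ion is captured far faster than its C9=C bond can rotate, so the Z geometry should be kept.

## Compound list

1 | cyclopent-2-en-1-one | O=C1C=CCC1 | starting material
2 | bromomagnesium (3S)-3-(prop-1-en-2-yl)cyclopent-1-en-1-olate | Br[Mg]OC1=C[C@@H](C(C)=C)CC1 | intermediate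
3 | (2R,3S)-2-allyl-3-(prop-1-en-2-yl)cyclopentan-1-one | O=C1CC[C@H](C(C)=C)[C@H]1CC=C | intermediate
4 | cyclopentane-1,3-dione | O=C1CCC(=O)C1 | starting material
5 | 3-bromocyclopent-2-en-1-one | O=C1C=C(Br)CC1 | intermediate
6 | (1R)-3-bromocyclopent-2-en-1-ol | O[C@H]1C=C(Br)CC1 | intermediate
7 | (1R)-3-bromocyclopent-2-en-1-yl methyl carbonate | COC(=O)O[C@H]1C=C(Br)CC1 | intermediate
8 | dimethyl malonate | COC(=O)CC(=O)OC | starting material
9 | dimethyl 2-[(1S)-3-bromocyclopent-2-en-1-yl]propanedioate | COC(=O)C(C(=O)OC)[C@H]1C=C(Br)CC1 | intermediate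
10 | methyl 2-[(1S)-3-bromocyclopent-2-en-1-yl]acetate | COC(=O)C[C@H]1C=C(Br)CC1 | intermediate
11 | 2-[(1S)-3-bromocyclopent-2-en-1-yl]ethan-1-ol | OCC[C@H]1C=C(Br)CC1 | intermediate
12 | {2-[(1S)-3-bromocyclopent-2-en-1-yl]ethoxy}(tert-butyl)dimethylsilane | CC(C)(C)[Si](C)(C)OCC[C@H]1C=C(Br)CC1 | intermediate
13 | [(3S)-3-{2-[(tert-butyldimethylsilyl)oxy]ethyl}cyclopent-1-en-1-yl]lithium | CC(C)(C)[Si](C)(C)OCC[C@H]1C=C([Li])CC1 | intermediate
14 | bicyclopentyl allylic alcohol, (1S,2R,3S)-cyclopentanol, (3S)-cyclopentenyl | CC(C)(C)[Si](C)(C)OCC[C@H]1C=C(CC1)[C@]2(O)CC[C@H](C(C)=C)[C@H]2CC=C | intermediate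
15 | bicyclopentyl epoxy alcohol (epoxide anti to the C2 arm) | CC(C)(C)[Si](C)(C)OCC[C@@H]1CC[C@@]2([C@]3(O)CC[C@H](C(C)=C)[C@H]3CC=C)O[C@@H]12 | intermediate
16 | (1S,2S,5S,9S,10R)-1-hydroxyspiro[4.5]decan-6-one with 10-allyl, 9-isopropenyl and 2-(2-TBSO-ethyl) | CC(C)(C)[Si](C)(C)OCC[C@@H]1CC[C@]2([C@H](CC=C)[C@@H](C(C)=C)CCC2=O)[C@H]1O | intermediate
17 | C1 TBS ether of 16 | CC(C)(C)[Si](C)(C)OCC[C@@H]1CC[C@]2([C@H](CC=C)[C@@H](C(C)=C)CCC2=O)[C@H]1O[Si](C)(C)C(C)(C)C | intermediate
18 | (6S)-6-methyl-6-ol from 17 | CC(C)(C)[Si](C)(C)OCC[C@@H]1CC[C@]2([C@H](CC=C)[C@@H](C(C)=C)CC[C@]2(C)O)[C@H]1O[Si](C)(C)C(C)(C)C | intermediate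
19 | 3-(disiamylboryl)propyl compound from 18 | CC(C)(C)[Si](C)(C)OCC[C@@H]1CC[C@]2([C@H](CCCB(C(C)C(C)C)C(C)C(C)C)[C@@H](C(C)=C)CC[C@]2(C)O)[C@H]1O[Si](C)(C)C(C)(C)C | intermediate
20 | C10 3-hydroxypropyl compound | CC(C)(C)[Si](C)(C)OCC[C@@H]1CC[C@]2([C@H](CCCO)[C@@H](C(C)=C)CC[C@]2(C)O)[C@H]1O[Si](C)(C)C(C)(C)C | intermediate
21 | TBDPS ether of 20 | CC(C)(C)[Si](C)(C)OCC[C@@H]1CC[C@]2([C@H](CCCO[Si](c3ccccc3)(c3ccccc3)C(C)(C)C)[C@@H](C(C)=C)CC[C@]2(C)O)[C@H]1O[Si](C)(C)C(C)(C)C | intermediate
22 | C9 3-hydroxyprop-1-en-2-yl compound (allylic alcohol) | CC(C)(C)[Si](C)(C)OCC[C@@H]1CC[C@]2([C@H](CCCO[Si](c3ccccc3)(c3ccccc3)C(C)(C)C)[C@@H](C(=C)CO)CC[C@]2(C)O)[C@H]1O[Si](C)(C)C(C)(C)C | intermediate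
23 | C9 3-oxoprop-1-en-2-yl compound (2-substituted acrolein) | CC(C)(C)[Si](C)(C)OCC[C@@H]1CC[C@]2([C@H](CCCO[Si](c3ccccc3)(c3ccccc3)C(C)(C)C)[C@@H](C(=C)C=O)CC[C@]2(C)O)[C@H]1O[Si](C)(C)C(C)(C)C | intermediate
24 | (Z)-2-(spirodecan-9-ylidene)propanal | CC(C)(C)[Si](C)(C)OCC[C@@H]1CC[C@]2([C@H](CCCO[Si](c3ccccc3)(c3ccccc3)C(C)(C)C)/C(=C(/C)C=O)CC[C@]2(C)O)[C@H]1O[Si](C)(C)C(C)(C)C | intermediate
25 | dimethyl acetal with free 2-hydroxyethyl arm | OCC[C@@H]1CC[C@]2([C@H](CCCO[Si](c3ccccc3)(c3ccccc3)C(C)(C)C)/C(=C(/C)C(OC)OC)CC[C@]2(C)O)[C@H]1O[Si](C)(C)C(C)(C)C | intermediate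
26 | C2 acetaldehyde | O=CC[C@@H]1CC[C@]2([C@H](CCCO[Si](c3ccccc3)(c3ccccc3)C(C)(C)C)/C(=C(/C)C(OC)OC)CC[C@]2(C)O)[C@H]1O[Si](C)(C)C(C)(C)C | intermediate
27 | 6-methylhept-5-en-2-one | CC(=O)CCC=C(C)C | starting material
28 | lithium 6-methylhepta-1,5-dien-2-olate | [Li]OC(=C)CCC=C(C)C | intermediate
29 | 6-methylhepta-1,5-dien-2-yl trifluoromethanesulfonate | C=C(OS(=O)(=O)C(F)(F)F)CCC=C(C)C | intermediate
30 | acrolein | C=CC=O | starting material
31 | (2E)-8-methyl-4-methylidenenona-2,7-dienal | O=C/C=C/C(=C)CCC=C(C)C | intermediate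
32 | aldol adduct of 26 and 31 (two new centres undefined) | O=CC(C(O)/C=C/C(=C)CCC=C(C)C)[C@@H]1CC[C@]2([C@H](CCCO[Si](c3ccccc3)(c3ccccc3)C(C)(C)C)/C(=C(/C)C(OC)OC)CC[C@]2(C)O)[C@H]1O[Si](C)(C)C(C)(C)C | intermediate
33 | (2E,4E)-trienal | C=C(/C=C/C=C(/C=O)[C@@H]1CC[C@]2([C@H](CCCO[Si](c3ccccc3)(c3ccccc3)C(C)(C)C)/C(=C(/C)C(OC)OC)CC[C@]2(C)O)[C@H]1O[Si](C)(C)C(C)(C)C)CCC=C(C)C | intermediate
34 | (2E,4E)-trienol, protected | C=C(/C=C/C=C(/CO)[C@@H]1CC[C@]2([C@H](CCCO[Si](c3ccccc3)(c3ccccc3)C(C)(C)C)/C(=C(/C)C(OC)OC)CC[C@]2(C)O)[C@H]1O[Si](C)(C)C(C)(C)C)CCC=C(C)C | intermediate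
35 | tetraol dimethyl acetal | C=C(/C=C/C=C(/CO)[C@@H]1CC[C@]2([C@H](CCCO)/C(=C(/C)C(OC)OC)CC[C@]2(C)O)[C@H]1O)CCC=C(C)C | intermediate
36 | CNP0246965.1 | C=C(/C=C/C=C(/CO)[C@@H]1CC[C@]2([C@H](CCCO)/C(=C(/C)C=O)CC[C@]2(C)O)[C@H]1O)CCC=C(C)C | target

## Step count and risks

Total step count: 25. Longest linear sequence: 22 steps, from cyclopentane-1,3-dione (steps 2–19 and 22–25).

**Step 17 (moving the C=C into the tetrasubstituted position).**
- What may go wrong: the hydride catalyst may stall at the 2-substituted acrolein. It may run on to ring-endocyclic β,γ-isomers, which would also endanger C10. It may decarbonylate the aldehyde, or it may equilibrate to a poor Z/E distribution.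
- Fallback: from 23, Rh-catalysed 1,4-hydrosilylation (Et3SiH, RhCl(PPh3)3, THF) would give the C9 1-(triethylsiloxy)prop-1-en-2-yl compound F1. Saegusa–Ito oxidation (Pd(OAc)2, MeCN) would then remove the C9 hydrogen by β-hydride elimination and return to the route at 24. Material that loses a methyl hydrogen instead reverts to 23 and is recycled.

**Step 1 (asymmetric conjugate isopropenylation with enolate allylation).**
- What may go wrong: an sp2 Grignard reagent on the small, flat cyclopentenone may give poor facial selectivity or competing 1,2-addition. Proton exchange of the enolate may lead to over-allylation.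
- Fallback: from 1, the same addition–allylation without chiral ligand (CuBr·SMe2 only) would give 3 together with its enantiomer (2S,3R)-2-allyl-3-(prop-1-en-2-yl)cyclopentan-1-one F2. Under the conditions of step 9 the enantiopure alkenyllithium 13 converts this racemate into 14 and the diastereomeric (1R,2S,3R)-cyclopentanol adduct F3. These are separated by chromatography, so the absolute configuration then rests on the CBS-derived centre alone. The route is rejoined at 14.

**Step 11 (semipinacol ring enlargement).**
- What may go wrong: C7 may migrate in competition with C10. Proton loss from C4 may give an allylic alcohol. The isopropenyl group may capture the developing C5 cation. The five-to-six enlargement may simply be sluggish.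
- Fallback: from 15, silylation of the tertiary hydroxyl (TMS-imidazole, CH2Cl2) would give the epoxy trimethylsilyl ether F4. Its Suzuki–Tsuchihashi rearrangement (TiCl4, CH2Cl2, −78 °C, aqueous work-up) replaces the chelated free carbinol by a silyl ether terminus whose loss drives ketone formation at low temperature. The route is rejoined at 16.

Further compounds
F1 | step 17 | C9 1-(triethylsiloxy)prop-1-en-2-yl compound (silyl enol ether of the saturated aldehyde, E/Z undefined) | CC(C)(C)[Si](C)(C)OCC[C@@H]1CC[C@]2([C@H](CCCO[Si](c3ccccc3)(c3ccccc3)C(C)(C)C)[C@@H](C(C)=CO[Si](CC)(CC)CC)CC[C@]2(C)O)[C@H]1O[Si](C)(C)C(C)(C)C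
F2 | step 1 | (2S,3R)-2-allyl-3-(prop-1-en-2-yl)cyclopentan-1-one | O=C1CC[C@@H](C(C)=C)[C@@H]1CC=C
F3 | step 1 | (1R,2S,3R)-2-allyl-1-[(3S)-3-{2-[(tert-butyldimethylsilyl)oxy]ethyl}cyclopent-1-en-1-yl]-3-(prop-1-en-2-yl)cyclopentan-1-ol | CC(C)(C)[Si](C)(C)OCC[C@H]1C=C(CC1)[C@@]2(O)CC[C@@H](C(C)=C)[C@@H]2CC=C
F4 | step 11 | trimethylsilyl ether of 15 at the tertiary carbinol | CC(C)(C)[Si](C)(C)OCC[C@@H]1CC[C@@]2([C@]3(O[Si](C)(C)C)CC[C@H](C(C)=C)[C@H]3CC=C)O[C@@H]12
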